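The dihydropyran ring is cut at C5–C6, so that C6 is traced back to a formate on the C2 oxygen. The key step exploits the fact that C4 of the ring carries two CH2–C(=O) branches, ring carbon C5 with its ester and the exocyclic acetate chain: in the precursor these are two identical methyl acetate arms on a non-stereogenic carbon. An intramolecular Claisen formyl transfer from O1 to one arm closes the ring, makes the C5–C6 bond and turns C4 into a stereocentre under control of C2 and C3. The precursor is an acyclic (2R,3S) β-formyloxy tert-butyl ester with both centres set by one enzymatic reduction.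

Key step: step 4

Remark on the chemistry: ring atoms are numbered O1, C2 (CH3), C3 (CHO), C4 (side chain), C5 (CO2CH3), C6 (enol ether CH). The target is then (2S,3R,4R), with the methyl group and the side chain cis and the formyl group trans to both. The ketoreductase of step 2 is assumed to come from a commercial screening panel. The tert-butyl ester is kept as the C3 spectator because it is the ester least prone to enolisation and can be removed later without touching the methyl esters.

Step 1
Reactants: 1 tert-butyl acetoacetate; 2 dimethyl (E)-glutaconate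
Product: 3 1-tert-butyl 5-methyl 2-acetyl-3-(2-methoxy-2-oxoethyl)pentanedioate (racemic at C2)
Conditions: 1 (2 equiv), DBU (0.2 equiv), THF, 0 °C to rt, 2 added slowly
Reagents that add atoms: none
Why: Michael addition: the DBU-generated enolate of the β-keto ester adds to C3 of the glutaconate, which makes the two CH2CO2Me arms identical, and catalytic amidine with the donor in excess and slow addition of 2 should keep glutaconate self-addition and Claisen cyclisation of the adduct in check; the new C2 centre forms racemic and stays configurationally labile, as step 2 requires.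

Step 2
Reactants: 3 1-tert-butyl 5-methyl 2-acetyl-3-(2-methoxy-2-oxoethyl)pentanedioate
Product: 4 tert-butyl (2R,3S)-2-(1,5-dimethoxy-1,5-dioxopentan-3-yl)-3-hydroxybutanoate
Conditions: KRED ((S)-carbinol- and syn-selective, from a screening panel), NADP+ (cat.), iPrOH, phosphate buffer pH 7.5, DMSO (5%), 30 °C
Reagents that add atoms: none
Why: Ketoreductase reduction with dynamic kinetic resolution, a known reaction type for α-substituted β-keto esters: the enzyme transfers hydride from NADPH to one face of the methyl ketone, which sets the (3S) carbinol, and accepts only the (2R) enantiomer of 3 while the other racemises through the enol at pH 7.5, which sets C2 and gives the 2,3-syn isomer.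

Step 3
Reactants: 4 tert-butyl (2R,3S)-2-(1,5-dimethoxy-1,5-dioxopentan-3-yl)-3-hydroxybutanoate
Product: 5 tert-butyl (2R,3S)-2-(1,5-dimethoxy-1,5-dioxopentan-3-yl)-3-(formyloxy)butanoate
Conditions: HCO2Ac (preformed), pyridine, CH2Cl2, 0 °C
Reagents that add atoms: acetic formic anhydride, CC(=O)OC=O
Why: O-Formylation of a secondary alcohol with a mixed anhydride: the formyl carbonyl of acetic formic anhydride is the more electrophilic and less hindered one, no stereocentre is involved, and pyridine at 0 °C is too weak a base to eliminate the new β-formyloxy group.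

Step 4
Reactants: 5 tert-butyl (2R,3S)-2-(1,5-dimethoxy-1,5-dioxopentan-3-yl)-3-(formyloxy)butanoate
Product: 7 3-tert-butyl 5-methyl (2S,3R,4R)-4-(2-methoxy-2-oxoethyl)-2-methyl-3,4-dihydro-2H-pyran-3,5-dicarboxylate, via lactol 6 (not isolated)
Conditions: TiCl4 (2.2 equiv), Et3N (2.6 equiv), CH2Cl2 (0.02 M), −78 to −40 °C; 1 M HCl; then PPTS (cat.), MgSO4, CH2Cl2, rt
Reagents that add atoms: none
Why: Proposed new method: TiCl4 with Et3N soft-enolises one CH2CO2Me arm to a trichlorotitanium enolate whose α-carbon (the future C5) adds to the Lewis-acid-activated formate carbonyl (the future C6) held on O1, a 1,5 O-to-C formyl shift that leaves the α-formyl ester in equilibrium with lactol 6, which PPTS dehydrates to the conjugated enol ether. The closest known reactions are the TiCl4/amine crossed Claisen formylation of methyl esters with methyl formate, the Ti-Dieckmann cyclisation and the Baker–Venkataraman O-to-C acyl transfer. The pyran ring closes in a 6-exo-trig mode, with the formate C=O outside and O1 inside the forming ring. C4 becomes stereogenic by the choice between its two diastereotopic arms, controlled by the resident C2 and C3 centres: only one arm can reach the formate through a chair in which the C2 methyl, the C3 CO2tBu and the spectator arm are all equatorial, and this chair is the least crowded rotamer of the 2,3-syn precursor (extended CH3–C2–C3–C4 chain, C4–H flanked by C2 and the ester), so the side chain should end up cis to the methyl and trans to the C3 ester, that is (4R). The step needs enolisation of an arm in preference to C3–H (a C3 enolate would expel formate) and an intact tert-butyl ester; the hindered tertiary C3–H beside the bulky ester, the short exposure below −40 °C and high dilution against intermolecular transfer should provide both. No other carbonyl is within reach of the arm enolate except through a four-membered ring, so formyl transfer is its only cyclisation.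

Step 5
Reactants: 7 3-tert-butyl 5-methyl (2S,3R,4R)-4-(2-methoxy-2-oxoethyl)-2-methyl-3,4-dihydro-2H-pyran-3,5-dicarboxylate
Product: 8 (2S,3R,4R)-5-(methoxycarbonyl)-4-(2-methoxy-2-oxoethyl)-2-methyl-3,4-dihydro-2H-pyran-3-carboxylic acid
Conditions: TFA/CH2Cl2 (1:3), 0 °C to rt
Reagents that add atoms: none
Why: Acidolysis of a tert-butyl ester through the tert-butyl cation, which leaves as isobutene; the two methyl esters and the enol ether, a vinylogous carbonate, are inert to anhydrous TFA and no stereocentre is touched.

Step 6
Reactants: 8 (2S,3R,4R)-5-(methoxycarbonyl)-4-(2-methoxy-2-oxoethyl)-2-methyl-3,4-dihydro-2H-pyran-3-carboxylic acid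
Product: 9 methyl (2S,3S,4R)-3-(hydroxymethyl)-4-(2-methoxy-2-oxoethyl)-2-methyl-3,4-dihydro-2H-pyran-5-carboxylate
Conditions: BH3·SMe2 (1.5 equiv), THF, 0 °C to rt; MeOH, then H2O
Reagents that add atoms: none
Why: Borane reduction of a carboxylic acid through its acyloxyborane, which is much faster than reduction of the methyl esters or hydroboration of the electron-poor push–pull enol ether; the C3 descriptor changes from R to S only because the priorities change.

Step 7
Reactants: 9 methyl (2S,3S,4R)-3-(hydroxymethyl)-4-(2-methoxy-2-oxoethyl)-2-methyl-3,4-dihydro-2H-pyran-5-carboxylate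
Product: 10 2-[(2S,3S,4R)-3-(hydroxymethyl)-5-(methoxycarbonyl)-2-methyl-3,4-dihydro-2H-pyran-4-yl]acetic acid
Conditions: LiOH·H2O (1.2 equiv), THF/H2O (3:1), 0 °C; then 1 M HCl to pH 4
Reagents that add atoms: lithium hydroxide, [Li+].[OH-]
Why: Saponification: hydroxide cleaves the saturated side-chain ester far faster than the C5 ester, which is a deactivated vinylogous carbonate, and any fused δ-lactone formed from 9 by attack of the CH2OH group on that same ester opens to the same carboxylate; no aldehyde is present yet, so base cannot open the ring by β-elimination.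

Step 8
Reactants: 10 2-[(2S,3S,4R)-3-(hydroxymethyl)-5-(methoxycarbonyl)-2-methyl-3,4-dihydro-2H-pyran-4-yl]acetic acid
Product: 11 2-[(2S,3R,4R)-3-formyl-5-(methoxycarbonyl)-2-methyl-3,4-dihydro-2H-pyran-4-yl]acetic acid
Conditions: Dess–Martin periodinane (1.2 equiv), CH2Cl2, 0 °C to rt
Reagents that add atoms: none
Why: Dess–Martin oxidation of the primary alcohol to the aldehyde, fast and free of base, so that the epimerisable C3 centre and the β-alkoxy aldehyde are not exposed to conditions for enolisation or ring opening, and the free carboxylic acid is tolerated.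

Step 9
Reactants: 11 2-[(2S,3R,4R)-3-formyl-5-(methoxycarbonyl)-2-methyl-3,4-dihydro-2H-pyran-4-yl]acetic acid; 12 hydroxytyrosol
Product: 13 methyl (2S,3R,4R)-4-{2-[2-(3,4-dihydroxyphenyl)ethoxy]-2-oxoethyl}-3-formyl-2-methyl-3,4-dihydro-2H-pyran-5-carboxylate
Conditions: PPh3 (1.3 equiv), DIAD (1.3 equiv), THF, 0 °C to rt
Reagents that add atoms: none
Why: Mitsunobu esterification: the carboxylic acid is the only partner acidic enough to protonate the PPh3–DIAD betaine at once and only the primary aliphatic hydroxyl of 12 forms an alkoxyphosphonium ion, so the carboxylate alkylates at that carbon while the catechol hydroxyls stay free, and the near-neutral medium spares the aldehyde and all three stereocentres.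

Compound list
1 | tert-butyl acetoacetate | CC(=O)CC(=O)OC(C)(C)C | starting material
2 | dimethyl (E)-glutaconate | COC(=O)C/C=C/C(=O)OC | starting material
3 | 1-tert-butyl 5-methyl 2-acetyl-3-(2-methoxy-2-oxoethyl)pentanedioate (racemic) | CC(=O)C(C(=O)OC(C)(C)C)C(CC(=O)OC)CC(=O)OC | intermediate
4 | tert-butyl (2R,3S)-2-(1,5-dimethoxy-1,5-dioxopentan-3-yl)-3-hydroxybutanoate | O[C@@H](C)[C@H](C(=O)OC(C)(C)C)C(CC(=O)OC)CC(=O)OC | intermediate
5 | tert-butyl (2R,3S)-2-(1,5-dimethoxy-1,5-dioxopentan-3-yl)-3-(formyloxy)butanoate | O=CO[C@@H](C)[C@H](C(=O)OC(C)(C)C)C(CC(=O)OC)CC(=O)OC | intermediate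
6 | lactol: 3-tert-butyl 5-methyl (2S,3R,4R)-6-hydroxy-4-(2-methoxy-2-oxoethyl)-2-methyloxane-3,5-dicarboxylate, epimer mixture at C5 and C6, in equilibrium with the open hydroxy formyl ester | COC(=O)C1C(O)O[C@@H](C)[C@H](C(=O)OC(C)(C)C)[C@H]1CC(=O)OC | intermediate
7 | 3-tert-butyl 5-methyl (2S,3R,4R)-4-(2-methoxy-2-oxoethyl)-2-methyl-3,4-dihydro-2H-pyran-3,5-dicarboxylate | COC(=O)C1=CO[C@@H](C)[C@H](C(=O)OC(C)(C)C)[C@H]1CC(=O)OC | intermediate
8 | (2S,3R,4R)-5-(methoxycarbonyl)-4-(2-methoxy-2-oxoethyl)-2-methyl-3,4-dihydro-2H-pyran-3-carboxylic acid | COC(=O)C1=CO[C@@H](C)[C@H](C(=O)O)[C@H]1CC(=O)OC | intermediate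
9 | methyl (2S,3S,4R)-3-(hydroxymethyl)-4-(2-methoxy-2-oxoethyl)-2-methyl-3,4-dihydro-2H-pyran-5-carboxylate | COC(=O)C1=CO[C@@H](C)[C@H](CO)[C@H]1CC(=O)OC | intermediate
10 | 2-[(2S,3S,4R)-3-(hydroxymethyl)-5-(methoxycarbonyl)-2-methyl-3,4-dihydro-2H-pyran-4-yl]acetic acid | COC(=O)C1=CO[C@@H](C)[C@H](CO)[C@H]1CC(=O)O | intermediate
11 | 2-[(2S,3R,4R)-3-formyl-5-(methoxycarbonyl)-2-methyl-3,4-dihydro-2H-pyran-4-yl]acetic acid | COC(=O)C1=CO[C@@H](C)[C@H](C=O)[C@H]1CC(=O)O | intermediate
12 | hydroxytyrosol, 2-(3,4-dihydroxyphenyl)ethanol | OCCc1ccc(O)c(O)c1 | starting material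
13 | methyl (2S,3R,4R)-4-{2-[2-(3,4-dihydroxyphenyl)ethoxy]-2-oxoethyl}-3-formyl-2-methyl-3,4-dihydro-2H-pyran-5-carboxylate | COC(=O)C1=CO[C@@H](C)[C@H](C=O)[C@H]1CC(=O)OCCc1ccc(O)c(O)c1 | target

Total step count: 9. Longest linear sequence: 9 steps (from 1 and 2 to 13).

Steps most likely to fail

Step 4 (key step). The enolate may choose the other arm and give the C4 epimer; enolisation at C3–H with loss of formate, Lewis-acid cleavage of the tert-butyl ester, or intermolecular formyl transfer may also compete. The fallback uses known chemistry and puts the arm selection under thermodynamic control. It sets out from 4: lactonisation onto one arm with removal of methanol (PPTS, toluene, 80 °C, molecular sieves) should collect the material in the all-equatorial δ-lactone tert-butyl (2S,3R,4S)-4-(2-methoxy-2-oxoethyl)-2-methyl-6-oxooxane-3-carboxylate F1. Enolisation of the lactone CH2, the most acidic and least hindered C–H, with LDA at −78 °C and trapping with methyl formate gives the α-hydroxymethylene lactone tert-butyl (2S,3R,4R)-5-(hydroxymethylidene)-4-(2-methoxy-2-oxoethyl)-2-methyl-6-oxooxane-3-carboxylate F2. Acid-catalysed methanolysis (Korte rearrangement of an α-acyl lactone; CSA cat., MeOH, rt) opens the lactone to the methyl ester, closes the freed C2 hydroxyl onto the formyl carbon and dehydrates, which comes back to the route at 7.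

Step 2. The enzyme may not accept the α-branched substrate, may deliver the anti series, or the α-centre may racemise too slowly for the resolution to be dynamic. The fallback sets out from 3: Noyori hydrogenation (H2, RuCl2[(S)-BINAP] cat., MeOH, 50 °C) should set the (3S) carbinol by ligand control without relying on C2. The two C2 epimers are separated by chromatography; the syn epimer is 4, where the route is rejoined. The anti epimer tert-butyl (2S,3S)-2-(1,5-dimethoxy-1,5-dioxopentan-3-yl)-3-hydroxybutanoate F3 is oxidised back to 3 with Dess–Martin periodinane and recycled.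

Step 8. Lactonisation of the δ-hydroxy acid onto its own carboxyl group may outrun the oxidation, already during the acidification of step 7. The fallback sets out from 9 and reverses the order: Dess–Martin oxidation of 9 gives the aldehyde diester methyl (2S,3R,4R)-3-formyl-4-(2-methoxy-2-oxoethyl)-2-methyl-3,4-dihydro-2H-pyran-5-carboxylate F4. Pig liver esterase in phosphate buffer at pH 7 then hydrolyses the unhindered saturated methyl ester without base, which comes back to the route at 11.

Further compounds
F1 | step 4 | tert-butyl (2S,3R,4S)-4-(2-methoxy-2-oxoethyl)-2-methyl-6-oxooxane-3-carboxylate | C1C(=O)O[C@@H](C)[C@H](C(=O)OC(C)(C)C)[C@H]1CC(=O)OC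
F2 | step 4 | tert-butyl (2S,3R,4R)-5-(hydroxymethylidene)-4-(2-methoxy-2-oxoethyl)-2-methyl-6-oxooxane-3-carboxylate | OC=C1C(=O)O[C@@H](C)[C@H](C(=O)OC(C)(C)C)[C@H]1CC(=O)OC
F3 | step 2 | tert-butyl (2S,3S)-2-(1,5-dimethoxy-1,5-dioxopentan-3-yl)-3-hydroxybutanoate | O[C@@H](C)[C@@H](C(=O)OC(C)(C)C)C(CC(=O)OC)CC(=O)OC
F4 | step 8 | methyl (2S,3R,4R)-3-formyl-4-(2-methoxy-2-oxoethyl)-2-methyl-3,4-dihydro-2H-pyran-5-carboxylate | COC(=O)C1=CO[C@@H](C)[C@H](C=O)[C@H]1CC(=O)OC
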